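**Retrosynthetic overview**
1. Plakortolide S ⇐ diimide saturation of a C8=C9 alkene ⇐ cross-metathesis of a 6-allyl bicyclic peroxylactone with 4-(non-8-enyl)phenol. The phenol comes from nona-1,8-diene and 4-iodophenol by hydroboration/Suzuki coupling.
2. The C6 quaternary peroxy carbon ⇐ allylsilane capture of the bicyclic peroxycarbenium ion released from a 6-methoxy peroxyketal. Attack is axial, cis to C4-O and trans to C4-CH3.
3. Both rings ⇐ one flask from an acyclic (R)-hydroxy dienoate. Selective ozonolysis in MeOH supplies the O-O bond, then a 6-exo peroxy-Michael addition closes the 1,2-dioxane first and lactonization closes the γ-lactone second.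
4. The C4 carbinol ⇐ chiral-diol-catalysed asymmetric methallylboration of methyl (E)-4-oxopent-2-enoate.

Assumption: the text uses plakortolide numbering (C1 lactone carbonyl, C3 peroxy CH, C4 lactone carbinol, C6 quaternary peroxy carbon, chain from C7), and the (R)-diol catalyst is taken to give the R carbinol as it does with aryl and alkenyl methyl ketones (the S catalyst is equally available if the check on 6 says otherwise).

**Step 1**
Reactants: 1 3-chloro-2-methylprop-1-ene (methallyl chloride); 2 triisopropyl borate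
Product: 4 diisopropyl (2-methylallyl)boronate, via methallylmagnesium chloride 3 (not isolated)
Conditions: Mg turnings, THF, 0 °C; add to 2, Et2O, −78 to 23 °C; HCl in Et2O (1 equiv), 0 °C; filter, distil
Reagents that add atoms: none
Why: Grignard formation and borylation, in which the allylic Grignard reagent adds once to B(OiPr)3 at low temperature and anhydrous HCl collapses the ate complex to the distillable boronate; no stereocentre is formed.

**Step 2**
Reactants: 4 diisopropyl (2-methylallyl)boronate; 5 methyl (E)-4-oxopent-2-enoate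
Product: 6 methyl (2E,4R)-4-hydroxy-4,6-dimethylhepta-2,6-dienoate
Conditions: 4 (1.5 equiv), (R)-3,3'-Br2-BINOL (15 mol %), PhCF3/PhMe 3:1, −35 °C, 24 h; aqueous work-up
Reagents that add atoms: none
Why: Chiral-diol-catalysed asymmetric allylboration of a ketone, in which exchange of one isopropoxide for the BINOL gives a more Lewis acidic boronate that reacts strictly 1,2 through a closed Zimmerman-Traxler chair (alkenyl arm equatorial, methyl axial) and delivers the methallyl group to the Re face, setting C4 as R.

**Step 3**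
Reactants: 6 methyl (2E,4R)-4-hydroxy-4,6-dimethylhepta-2,6-dienoate
Product: 9 (4aR,7aR)-3-methoxy-3,4a-dimethyl-4,4a,7,7a-tetrahydro-3H-furo[3,2-c][1,2]dioxin-6-one (both C6 epimers), via hydroperoxy ketal 7 (not isolated), via dioxane hydroxy ester 8 (not isolated)
Conditions: O3, CH2Cl2/MeOH 4:1, Sudan Red 7B, −78 °C; N2 purge; then Et3N (1 equiv), CF3CH2OH, −78 to 23 °C, 24 h, same flask
Reagents that add atoms: ozone, [O-][O+]=O; methanol, CO
Why: Proposed new method: ozone attacks only the electron-rich 1,1-disubstituted alkene (the enoate is far slower), the primary ozonide splits by the Criegee path mainly to formaldehyde and the ketone oxide, methanol traps this as hydroperoxy ketal 7, and Et3N then triggers a reversible 6-exo peroxy-Michael addition through a chair with C4-CH3 equatorial and C4-OH axial to give 8, whose cis hydroxy ester lactonizes to 9, so that C3 is set as R by C4 (any trans material reverts by retro-Michael, at the latest through the butenolide, which can only re-close cis) while the C6 ketal centre stays an inconsequential mixture; the closest known reaction types are ozonolysis in methanol to alpha-methoxy hydroperoxides and the amine-catalysed cyclization of hydroperoxy ketals onto enoates to 3-methoxy-1,2-dioxanes.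

**Step 4**
Reactants: 9 bicyclic methoxy peroxyketal lactone; 10 allyltrimethylsilane
Product: 12 (3S,4aR,7aR)-3-allyl-3,4a-dimethyl-4,4a,7,7a-tetrahydro-3H-furo[3,2-c][1,2]dioxin-6-one, via peroxycarbenium triflate 11 (not isolated)
Conditions: 10 (3 equiv), TMSOTf (0.3 equiv), CH2Cl2, −78 to −40 °C
Reagents that add atoms: none
Why: Hosomi-Sakurai allylation of a peroxycarbenium ion, in which TMSOTf ionizes the more basic methoxy group of either C6 epimer to the same cation 11, whose favoured half-chair has C4-O pseudoaxial (attracted to the cationic carbon) and C4-CH3 and C3-CH2 pseudoequatorial, so that the stereoelectronically preferred axial attack (the other face would meet an axial C4-CH3) places allyl cis to C4-O, which is S at C6.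

**Step 5**
Reactants: 13 nona-1,8-diene; 14 4-iodophenol
Product: 16 4-(non-8-en-1-yl)phenol, via B-nonenyl-9-BBN 15 (not isolated)
Conditions: 13 (3 equiv), 9-BBN (1 equiv), THF, 0 to 23 °C; then 14, PdCl2(dppf) (3 mol %), 3 M aq NaOH (3 equiv), THF, 65 °C
Reagents that add atoms: none
Why: Anti-Markovnikov hydroboration followed by B-alkyl Suzuki-Miyaura coupling, in which the excess of diene keeps hydroboration at one end and the hydroxide-activated alkylborane transfers its primary alkyl group to the arylpalladium iodide; no stereocentre is formed.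

**Step 6**
Reactants: 12 6-allyl bicyclic peroxylactone; 16 4-(non-8-en-1-yl)phenol
Product: 17 (3S,4aR,7aR)-3-[(2E)-10-(4-hydroxyphenyl)dec-2-en-1-yl]-3,4a-dimethyl-4,4a,7,7a-tetrahydro-3H-furo[3,2-c][1,2]dioxin-6-one (E major)
Conditions: 16 (3 equiv), second-generation Grubbs catalyst (H2IMes)(PCy3)Cl2Ru=CHPh (5 mol %), CH2Cl2, 40 °C
Reagents that add atoms: none
Why: Olefin cross-metathesis of two unhindered terminal alkenes, driven by loss of ethene and by the excess of cheap 16, with dialkyl peroxide, lactone and free phenol tolerated by the ruthenium carbene; the E/Z ratio does not matter and no stereocentre is touched.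

**Step 7**
Reactants: 17 unsaturated plakortolide precursor
Product: 18 plakortolide S, (3S,4aR,7aR)-3-[10-(4-hydroxyphenyl)decyl]-3,4a-dimethyl-4,4a,7,7a-tetrahydro-3H-furo[3,2-c][1,2]dioxin-6-one
Conditions: KO2CN=NCO2K (15 equiv), AcOH (30 equiv), MeOH/CH2Cl2 1:1, 0 to 23 °C
Reagents that add atoms: none
Why: Diimide reduction, a concerted metal-free syn transfer of two hydrogens to the unhindered C8=C9 alkene that leaves the O-O bond, the lactone, the arene and all three stereocentres untouched.

**Compound list**
1 | 3-chloro-2-methylprop-1-ene | C=C(C)CCl | starting material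
2 | triisopropyl borate | CC(C)OB(OC(C)C)OC(C)C | starting material
3 | (2-methylallyl)magnesium chloride | C=C(C)C[Mg]Cl | intermediate
4 | diisopropyl (2-methylallyl)boronate | C=C(C)CB(OC(C)C)OC(C)C | intermediate
5 | methyl (E)-4-oxopent-2-enoate | COC(=O)/C=C/C(C)=O | starting material
6 | methyl (2E,4R)-4-hydroxy-4,6-dimethylhepta-2,6-dienoate | COC(=O)/C=C/[C@](C)(O)CC(C)=C | intermediate
7 | methyl (2E,4R)-6-hydroperoxy-4-hydroxy-6-methoxy-4-methylhept-2-enoate (both C6 epimers) | COC(=O)/C=C/[C@](C)(O)CC(C)(OC)OO | intermediate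
8 | methyl 2-[(3R,4R)-4-hydroxy-6-methoxy-4,6-dimethyl-1,2-dioxan-3-yl]acetate (both C6 epimers) | COC(=O)C[C@H]1OOC(C)(OC)C[C@@]1(C)O | intermediate
9 | (4aR,7aR)-3-methoxy-3,4a-dimethyl-4,4a,7,7a-tetrahydro-3H-furo[3,2-c][1,2]dioxin-6-one (both epimers at the ketal carbon) | COC1(C)C[C@@]2(C)OC(=O)C[C@H]2OO1 | intermediate
10 | allyltrimethylsilane | C=CC[Si](C)(C)C | starting material
11 | (4aR,7aR)-3,4a-dimethyl-6-oxo-4,4a,7,7a-tetrahydrofuro[3,2-c][1,2]dioxin-2-ium trifluoromethanesulfonate | CC1=[O+]O[C@@H]2CC(=O)O[C@]2(C)C1.[O-]S(=O)(=O)C(F)(F)F | intermediate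
12 | (3S,4aR,7aR)-3-allyl-3,4a-dimethyl-4,4a,7,7a-tetrahydro-3H-furo[3,2-c][1,2]dioxin-6-one | C[C@]1(CC=C)C[C@@]2(C)OC(=O)C[C@H]2OO1 | intermediate
13 | nona-1,8-diene | C=CCCCCCC=C | starting material
14 | 4-iodophenol | Oc1ccc(I)cc1 | starting material
15 | 9-(non-8-en-1-yl)-9-borabicyclo[3.3.1]nonane | C=CCCCCCCCB1C2CCCC1CCC2 | intermediate
16 | 4-(non-8-en-1-yl)phenol | C=CCCCCCCCc1ccc(O)cc1 | intermediate
17 | (3S,4aR,7aR)-3-[(2E)-10-(4-hydroxyphenyl)dec-2-en-1-yl]-3,4a-dimethyl-4,4a,7,7a-tetrahydro-3H-furo[3,2-c][1,2]dioxin-6-one | C[C@]1(C/C=C/CCCCCCCc2ccc(O)cc2)C[C@@]2(C)OC(=O)C[C@H]2OO1 | intermediate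
18 | plakortolide S | C[C@]1(CCCCCCCCCCc2ccc(O)cc2)C[C@@]2(C)OC(=O)C[C@H]2OO1 | target

**Total step count:** 7. **Longest linear sequence:** 6 (steps 1, 2, 3, 4, 6, 7; step 5 is the side branch).

**Steps most likely to fail**

**Step 3.**
- Risks: the Criegee split can go the wrong way, giving the methyl ketone and formaldehyde oxide. Ozone can also attack the enoate, and the amine can open the dioxane by Kornblum-DeLaMare elimination at C3-H before the lactone closes.
- Fallback: it sets out from 6 and comes back at 9, and it builds the rings one at a time with the lactone first.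
- Irradiation of 6 (300 nm, MeCN) isomerizes the enoate to the Z form, which lactonizes at once to the butenolide (R)-5-methyl-5-(2-methylallyl)furan-2(5H)-one F1.
- Ozonolysis of F1 in CH2Cl2/MeOH at −78 °C gives (5R)-5-(2-hydroperoxy-2-methoxypropyl)-5-methylfuran-2(5H)-one F2. After evaporation of the volatiles, F2 is closed with Et2NH in CF3CH2OH.
- The tethered hydroperoxide can reach C3 of the flat butenolide only from the face of its own tether, so 9 forms cis-fused.

**Step 4.**
- Risks: the lactone carbonyl competes for the Lewis acid, and the cation can lose a proton or fragment at the O-O bond. An acyloxy group may also steer less strongly than an ether oxygen.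
- Fallback: it sets out from 6 and comes back at 12, and it moves the substitution to a monocyclic dioxane so that the lactone closes last.
- Silylation of 6 (Et3SiOTf, 2,6-lutidine, CH2Cl2) gives methyl (2E,4R)-4,6-dimethyl-4-(triethylsilyloxy)hepta-2,6-dienoate F3.
- Ozonolysis in CH2Cl2/MeOH gives methyl (2E,4R)-6-hydroperoxy-6-methoxy-4-methyl-4-(triethylsilyloxy)hept-2-enoate F4.
- Et3N in CF3CH2OH closes F4 to methyl 2-[(3R,4R)-6-methoxy-4,6-dimethyl-4-(triethylsilyloxy)-1,2-dioxan-3-yl]acetate F5, with the side chain and C4-CH3 equatorial and the silyloxy group axial.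
- Treatment of F5 with 10 and TMSOTf gives methyl 2-[(3R,4R,6S)-6-allyl-4,6-dimethyl-4-(triethylsilyloxy)-1,2-dioxan-3-yl]acetate F6, now under the stronger pseudoaxial-alkoxy control.
- HF-pyridine in THF removes the silyl group, and the freed alcohol lactonizes spontaneously to 12.

**Step 2.**
- Risks: a γ-keto enoate is an untested substrate for this catalysis, and an uncatalysed background addition to the activated ketone could erode the ee.
- Fallback: it sets out from 1 and comes back at 6, and it takes C4 from the chiral pool by self-regeneration of stereocentres.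
- The lithium enolate (LiN(i-Pr)2, THF, −78 °C) of commercial (2S,5S)-2-tert-butyl-5-methyl-1,3-dioxolan-4-one, the pivalaldehyde acetal of (S)-lactic acid, is alkylated with 1 (DMPU co-solvent). Alkylation occurs anti to the tert-butyl group and gives (2S,5R)-2-tert-butyl-5-methyl-5-(2-methylallyl)-1,3-dioxolan-4-one F7.
- i-Bu2AlH (CH2Cl2, −78 °C) reduces F7 to the lactol (2S,5R)-2-tert-butyl-5-methyl-5-(2-methylallyl)-1,3-dioxolan-4-ol F8.
- Ph3P=CHCO2Me (2.5 equiv, PhMe, 60 °C) traps the open-chain hydroxy aldehyde E-selectively as 6, with the R configuration fixed by the lactic acid centre.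

**Further compounds**
F1 | step 3 | (R)-5-methyl-5-(2-methylallyl)furan-2(5H)-one | CC(=C)C[C@@]1(C)OC(=O)C=C1
F2 | step 3 | (5R)-5-(2-hydroperoxy-2-methoxypropyl)-5-methylfuran-2(5H)-one (both ketal epimers) | COC(C)(OO)C[C@@]1(C)OC(=O)C=C1
F3 | step 4 | methyl (2E,4R)-4,6-dimethyl-4-(triethylsilyloxy)hepta-2,6-dienoate | COC(=O)/C=C/[C@](C)(O[Si](CC)(CC)CC)CC(C)=C
F4 | step 4 | methyl (2E,4R)-6-hydroperoxy-6-methoxy-4-methyl-4-(triethylsilyloxy)hept-2-enoate (both C6 epimers) | COC(=O)/C=C/[C@](C)(O[Si](CC)(CC)CC)CC(C)(OC)OO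
F5 | step 4 | methyl 2-[(3R,4R)-6-methoxy-4,6-dimethyl-4-(triethylsilyloxy)-1,2-dioxan-3-yl]acetate (both C6 epimers) | COC(=O)C[C@H]1OOC(C)(OC)C[C@@]1(C)O[Si](CC)(CC)CC
F6 | step 4 | methyl 2-[(3R,4R,6S)-6-allyl-4,6-dimethyl-4-(triethylsilyloxy)-1,2-dioxan-3-yl]acetate | COC(=O)C[C@H]1OO[C@@](C)(CC=C)C[C@@]1(C)O[Si](CC)(CC)CC
F7 | step 2 | (2S,5R)-2-tert-butyl-5-methyl-5-(2-methylallyl)-1,3-dioxolan-4-one | CC(C)(C)[C@@H]1OC(=O)[C@@](C)(CC(C)=C)O1
F8 | step 2 | (2S,5R)-2-tert-butyl-5-methyl-5-(2-methylallyl)-1,3-dioxolan-4-ol (both lactol epimers) | CC(C)(C)[C@@H]1OC(O)[C@@](C)(CC(C)=C)O1
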